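All runs were generated by integration for substances that don't exist; noise was put on by code.

Take the product share of a run as a share of its solid substrate charged, and carry it from the run whose initiator charge matches this flask.

| flask | solid substrate | partner | initiator | remark | time |
|---|---|---|---|---|---|
| gamma | 40 mM | 80 mM | 0.50 mM | run made earlier |  |
| alpha | 40 mM | 80 mM | 0.75 mM | run made earlier |  |
| theta | 20 mM | 80 mM | 1 mM | run made earlier |  |
| flask | 40 mM | 80.0 mM | 1.0 mM |  | 25 h |

* product at 25 h, in percent of the solid substrate charged
* concentration of starting material in solution at 25 h, in percent of saturation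

| run | time / h | product / % | starting material / % |
|---|---|---|---|
| gamma | 1.50 | 4.9 | 42.1 |
| gamma | 2.50 | 5.0 | 57.0 |
| gamma | 4.00 | 5.0 | 70.1 |
| gamma | 6.00 | 4.9 | 76.8 |
| gamma | 8.00 | 5.2 | 78.4 |
| gamma | 12.0 | 4.8 | 79.8 |
| gamma | 20.0 | 4.6 | 79.6 |
| alpha | 3.00 | 5.8 | 62.1 |
| alpha | 6.00 | 5.2 | 77.0 |
| alpha | 8.00 | 5.6 | 78.8 |
| alpha | 12.0 | 5.9 | 79.7 |
| alpha | 15.0 | 5.8 | 80.2 |
| alpha | 20.0 | 5.3 | 79.8 |
| theta | 2.00 | 11.9 | 87.9 |
| theta | 5.00 | 12.2 | 86.5 |
| theta | 10.0 | 12.4 | 85.7 |
| theta | 15.0 | 12.1 | 85.1 |
| theta | 20.0 | 12.9 | 84.1 |

(standard deviation of a reading: 0.3 percentage points)

- solid substrate is a solid; its amount is given per volume of the solution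
- the numbers in the tables scatter by 0.3 percentage points (one standard deviation)
- what may be going on: solid substrate <-> starting material; initiator -> 2 initiating radical; partner -> decomposed reagent; starting material + second chain carrier -> by-product + first chain carrier; starting material + initiating radical -> capped initiator + first chain carrier; partner + first chain carrier -> product + second chain carrier; 2 second chain carrier -> ended chains
- at the start none of the solid substrate is in solution
- starting material means what is dissolved; the solid is not counted in it

The bench rule, at fixed initiator and partner charges, is that a run stops at one amount of product, so its share goes inversely with the charge. The theta run has the flask's initiator charge, so I use the anchor share, the mean product share of theta, which is 12.3%. Scaling by the charge ratio, 0.500, gives 6.15% for the flask.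

Now find the border of this rule. In gamma, starting material climbs from 42.1% at 1.50 h to 79.8% at 12.0 h, while product reads 4.9% and then 4.8%, so product had stopped by the first reading. By then, starting material and product together came to 0.940 of theta's charge. The readings therefore vouch for the rule down to that multiple of theta's charge, and theta stands just above it.

For saturation, add gamma's plateau of starting material to my product share. That leaves about 14.0% of the flask's charge unaccounted for, which I take to be solid, so I expect a solution close to saturation.

The forecast gives 6.1% and 99.7%, holding that “Excess solid remains in the flask”.

The flask gives 6.08% and 99.8%.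

    solid substrate ⇌ starting material, rate k1*(cs1 - [starting material]) while solid is left; crystals form when [starting material] > cs1 (solubility = 32.0 mM, k = 1.50 × 10⁻⁴ /s)
    initiator → 2 initiating radical (k = 6.80 × 10⁻⁶ /s)
    partner → decomposed reagent (k = 0.00180 /s)
    starting material + second chain carrier → by-product + first chain carrier (k = 19000 /M/s)
    starting material + initiating radical → capped initiator + first chain carrier (k = 4.40 × 10⁵ /M/s)
    partner + first chain carrier → product + second chain carrier (k = 9800 /M/s)
    2 second chain carrier → ended chains (k = 6.00 × 10⁷ /M/s)

Apply the same reckoning to the neighbour flask, charged with 16 mM of solid substrate and otherwise unchanged. Its charge is 0.800 of theta's, below the border of 0.940, so the first readings do not vouch for it. The anchor share, scaled by the charge ratio, gives 15.4%, and the neighbour flask gives 15.2%. The neighbour flask's partner, charged at 5.00 equiv, is first to run out, with 0% of its charge left and 77.6 mM standing as decomposed reagent. The neighbour flask ends with 79.3% as starting material and 0% as solid substrate.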